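The route closes the cyclohexene last, around its trisubstituted C2=C3 alkene (ring numbering: C1 carries the quaternary side-chain carbon, C3 the methyl group, C6 the isopropenyl group). C2=C3 with its methyl is a propyne unit lying between the stereogenic allylic C1 and the C4 methylene. A C1–C6–C5–C4 chain that is nucleophilic at C1 (configurationally defined secondary boronic ester) and electrophilic at C4 (primary iodide) is therefore united with 1-propynyllithium: the alkynylboronate is alkylated at its methyl-bearing carbon by C4 while C1 migrates from boron to the other alkyne carbon with retention, forming C3–C4 and C1–C2 in one operation. The precursor is assembled by three stereospecific lithiation–borylations.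

Key step: step 14

Assumption: (S)-β-citronellene, (E)-geranylacetone, both enantiomers of sparteine, isopropenylboronic acid pinacol ester and 1-propynyllithium are taken as purchasable; Bpin = 4,4,5,5-tetramethyl-1,3,2-dioxaborolan-2-yl, TIB = 2,4,6-triisopropylbenzoyl.

Step 1
Reactants: 1 (S)-β-citronellene [(3S)-3,7-dimethylocta-1,6-diene]
Product: 3 (S)-4-methylhex-5-en-1-ol, via (S)-4-methylhex-5-enal 2 (not isolated)
Conditions: O3 (1 equiv, Sudan Red 7B end point), CH2Cl2/MeOH, −78 °C; then NaBH4, −78 → 0 °C
Reagents that add atoms: ozone, [O-][O+]=O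
Why: Chemoselective ozonolysis should cleave the electron-rich trisubstituted alkene well before the monosubstituted vinyl group, and in-pot borohydride reduction of aldehyde 2 gives the alcohol with the chiral-pool stereocentre untouched.

Step 2
Reactants: 3 (S)-4-methylhex-5-en-1-ol
Product: 4 (S)-6-iodo-3-methylhex-1-ene
Conditions: I2, PPh3, imidazole, CH2Cl2, 0 °C → rt
Reagents that add atoms: iodine, II
Why: Appel-type iodination converts the primary alcohol into the iodide by SN2 under neutral conditions that leave the vinyl group and the stereocentre alone.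

Step 3
Reactants: 4 (S)-6-iodo-3-methylhex-1-ene
Product: 6 (S)-4,4,5,5-tetramethyl-2-(4-methylhex-5-en-1-yl)-1,3,2-dioxaborolane, via alkyllithium 5 (not isolated)
Conditions: t-BuLi (2.1 equiv), Et2O/pentane, −78 °C; then i-PrOBpin, −78 °C → rt
Reagents that add atoms: 2-isopropoxy-4,4,5,5-tetramethyl-1,3,2-dioxaborolane, CC(C)OB1OC(C)(C)C(C)(C)O1
Why: Lithium–iodine exchange at −78 °C gives primary alkyllithium 5, which is borylated before 5-exo carbolithiation can set in; an anionic low-temperature route is used because radical borylations would cyclise this 5-hexenyl system.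

Step 4
Reactants: 7 (E)-geranylacetone [(5E)-6,10-dimethylundeca-5,9-dien-2-one]
Product: 8 (2S,5E)-6,10-dimethylundeca-5,9-dien-2-ol
Conditions: ADH-A (Prelog-selective alcohol dehydrogenase from Rhodococcus ruber), NAD+ (cat.), i-PrOH, phosphate buffer pH 7.5, 30 °C
Reagents that add atoms: none
Why: Enzymatic asymmetric ketone reduction: a Prelog-selective dehydrogenase delivers hydride to the Re face of the methyl ketone (as with the lower homologue sulcatone) and should set the (S)-carbinol, with i-PrOH recycling the cofactor.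

Step 5
Reactants: 8 (2S,5E)-6,10-dimethylundeca-5,9-dien-2-ol
Product: 9 (2R,5E)-6,10-dimethylundeca-5,9-dien-2-yl 2,4,6-triisopropylbenzoate
Conditions: 2,4,6-triisopropylbenzoic acid, PPh3, DIAD, THF, 0 °C → rt
Reagents that add atoms: 2,4,6-triisopropylbenzoic acid, CC(C)c1cc(C(C)C)c(C(=O)O)c(C(C)C)c1
Why: Mitsunobu esterification proceeds by SN2 inversion and turns the (S)-alcohol into the (R)-benzoate that serves as carbenoid precursor.

Step 6
Reactants: 9 (2R,5E)-6,10-dimethylundeca-5,9-dien-2-yl 2,4,6-triisopropylbenzoate; 6 (S)-4,4,5,5-tetramethyl-2-(4-methylhex-5-en-1-yl)-1,3,2-dioxaborolane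
Product: 12 2-[(3S,7R,10E)-3,7,11,15-tetramethylhexadeca-1,10,14-trien-7-yl]-4,4,5,5-tetramethyl-1,3,2-dioxaborolane (tertiary boronic ester), via lithiated benzoate 10 (not isolated), via boronate complex 11 (not isolated)
Conditions: s-BuLi, TMEDA, CPME, −60 °C; then 6, −60 → 40 °C
Reagents that add atoms: none
Why: Lithiation–borylation of a secondary dialkyl benzoate: carbonyl-directed deprotonation with retention gives configurationally stable 10, borylation with retention gives 11, and the 1,2-metallate shift of the primary alkyl group expels the benzoate with inversion, so the quaternary stereocentre is set stereospecifically by the carbinol configuration of 9.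

Step 7
Reactants: 13 3-((tert-butyldimethylsilyl)oxy)propan-1-ol
Product: 14 3-((tert-butyldimethylsilyl)oxy)propyl N,N-diisopropylcarbamate
Conditions: N,N-diisopropylcarbamoyl chloride, Et3N, CH2Cl2, reflux
Reagents that add atoms: N,N-diisopropylcarbamoyl chloride, CC(C)N(C(C)C)C(Cl)=O
Why: O-Carbamoylation of the primary alcohol installs the directing and leaving group for α-lithiation.

Step 8
Reactants: 14 3-((tert-butyldimethylsilyl)oxy)propyl N,N-diisopropylcarbamate; 15 isopropenylboronic acid pinacol ester
Product: 18 tert-butyldimethyl{[(3R)-4-methyl-3-(4,4,5,5-tetramethyl-1,3,2-dioxaborolan-2-yl)pent-4-en-1-yl]oxy}silane (allylic boronic ester), via lithiated carbamate 16 (not isolated), via boronate complex 17 (not isolated)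
Conditions: s-BuLi, (−)-sparteine, Et2O, −78 °C; then 15, −78 °C; then MgBr2·OEt2, reflux
Reagents that add atoms: none
Why: Lithiation–borylation: s-BuLi/(−)-sparteine removes the pro-S α-proton, borylation occurs with retention and the isopropenyl group migrates with inversion, which should set the future ring C6 centre under reagent control.

Step 9
Reactants: 18 allylic boronic ester
Product: 21 (2R)-4-((tert-butyldimethylsilyl)oxy)-2-(prop-1-en-2-yl)butan-1-ol, via chloromethyl boronate complex 19 (not isolated), via homologated boronic ester 20 (not isolated)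
Conditions: ClCH2I, n-BuLi, THF, −78 °C → rt; then NaOH, H2O2, THF/H2O, 0 °C
Reagents that add atoms: chloroiodomethane, ClCI; hydrogen peroxide, OO
Why: Matteson homologation: ClCH2Li made in situ adds to boron and the stereogenic allylic carbon migrates with retention onto the chloromethyl carbon, after which alkaline peroxide oxidises the primary C–B bond to the alcohol.

Step 10
Reactants: 21 (2R)-4-((tert-butyldimethylsilyl)oxy)-2-(prop-1-en-2-yl)butan-1-ol
Product: 22 (2R)-4-((tert-butyldimethylsilyl)oxy)-2-(prop-1-en-2-yl)butyl 2,4,6-triisopropylbenzoate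
Conditions: 2,4,6-triisopropylbenzoic acid, PPh3, DIAD, THF, 0 °C → rt
Reagents that add atoms: 2,4,6-triisopropylbenzoic acid, CC(C)c1cc(C(C)C)c(C(=O)O)c(C(C)C)c1
Why: Mitsunobu esterification of the primary alcohol gives the hindered benzoate needed for the next lithiation–borylation; no stereocentre is involved.

Step 11
Reactants: 22 (2R)-4-((tert-butyldimethylsilyl)oxy)-2-(prop-1-en-2-yl)butyl 2,4,6-triisopropylbenzoate; 12 tertiary boronic ester
Product: 25 tert-butyldimethyl{[(3S,4S)-3-(prop-1-en-2-yl)-4-(4,4,5,5-tetramethyl-1,3,2-dioxaborolan-2-yl)-4-[(3S,7S,10E)-3,7,11,15-tetramethylhexadeca-1,10,14-trien-7-yl]butyl]oxy}silane (secondary boronic ester), via lithiated benzoate 23 (not isolated), via boronate complex 24 (not isolated)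
Conditions: s-BuLi, (+)-sparteine, Et2O, −78 °C; then 12, −78 → 35 °C
Reagents that add atoms: none
Why: Lithiation–borylation with a hindered boronic ester: s-BuLi/(+)-sparteine removes the pro-R proton under reagent control, 23 is borylated with retention by 12, and the tertiary alkyl group migrates with retention at the quaternary carbon and inversion at the carbenoid carbon, which sets ring C1 and joins the two halves.

Step 12
Reactants: 25 secondary boronic ester (silyl ether)
Product: 26 (3S,4S)-3-(prop-1-en-2-yl)-4-(4,4,5,5-tetramethyl-1,3,2-dioxaborolan-2-yl)-4-[(3S,7S,10E)-3,7,11,15-tetramethylhexadeca-1,10,14-trien-7-yl]butan-1-ol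
Conditions: CSA (cat.), MeOH/CH2Cl2, 0 °C
Reagents that add atoms: none
Why: Acid-catalysed methanolysis cleaves the primary silyl ether under conditions mild enough for the pinacol boronate and the alkenes.

Step 13
Reactants: 26 boronic ester alcohol
Product: 27 2-[(1S,2S)-4-iodo-2-(prop-1-en-2-yl)-1-[(3S,7S,10E)-3,7,11,15-tetramethylhexadeca-1,10,14-trien-7-yl]butyl]-4,4,5,5-tetramethyl-1,3,2-dioxaborolane
Conditions: I2, PPh3, imidazole, CH2Cl2, 0 °C
Reagents that add atoms: iodine, II
Why: Appel-type iodination turns the primary alcohol into the electrophilic C4 terminus while the boronic ester is inert to Ph3P/I2.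

Step 14
Reactants: 27 iodo boronic ester; 28 1-propynyllithium
Product: 30 4,4,5,5-tetramethyl-2-[(5S,6R)-2-methyl-5-(prop-1-en-2-yl)-6-[(3S,7S,10E)-3,7,11,15-tetramethylhexadeca-1,10,14-trien-7-yl]cyclohex-1-en-1-yl]-1,3,2-dioxaborolane (the target carrying Bpin at ring C2), via alkynylboronate complex 29 (not isolated)
Conditions: THF, −78 °C, 1 h; then 45 °C
Reagents that add atoms: none
Why: Proposed new method: 1-propynyllithium adds reversibly to the boron of 27 to give alkynylboronate 29, whose ynamine-like methyl-bearing carbon displaces the tethered primary iodide while the C1–B bond shifts to the boron-bound alkyne carbon, so that C3–C4 (SN2 at C4) and C1–C2 (1,2-metallate shift) form in one operation and the neutral alkenyl boronate 30 results. The closest known reaction type is the electrophile-induced 1,2-migration of lithium alkynylborates on C-alkylation with alkyl halides, including intramolecular cases with a tethered leaving group, here extended to a boronic ester whose migrating group carries the electrophile. The six-membered carbocycle closes by a 6-exo-tet displacement at C4 that passes through a seven-membered boron-containing array (7-endo-dig with respect to the alkyne) and contracts as C1 shifts; because the new alkene is endocyclic, the migrating and alkylating carbons can only end up cis. No new stereocentre is formed: C1 migrates with retention, as in Zweifel and Matteson chemistry, so the configuration set in step 11 is carried over and C6, the quaternary carbon and the side-chain centre are untouched. The step needs C-alkylation within 29 to outrun alkylation of free propynyllithium and cyclobutane-forming substitution at C1; the tether, THF without dipolar additives (in which lithium acetylides alkylate iodides only sluggishly) and the hindered, poorly nucleophilic C1–B bond should secure this.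

Step 15
Reactants: 30 cyclohexenyl boronic ester
Product: 31 (3S,7S,10E)-3,7,11,15-tetramethyl-7-[(1S,6S)-3-methyl-6-(prop-1-en-2-yl)cyclohex-2-en-1-yl]hexadeca-1,10,14-triene (target)
Conditions: AgNO3 (cat.), Et3N, EtOH/H2O, 70 °C
Reagents that add atoms: none
Why: Base-promoted silver-catalysed protodeboronation should replace the sp2 C–B bond by C–H with the double bond held in place by the ring, under neutral conditions that avoid migration of the other alkenes.

Compound list
1 | (S)-β-citronellene, (3S)-3,7-dimethylocta-1,6-diene | C=C[C@@H](C)CCC=C(C)C | starting material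
2 | (S)-4-methylhex-5-enal | C=C[C@@H](C)CCC=O | intermediate
3 | (S)-4-methylhex-5-en-1-ol | C=C[C@@H](C)CCCO | intermediate
4 | (S)-6-iodo-3-methylhex-1-ene | C=C[C@@H](C)CCCI | intermediate
5 | (S)-(4-methylhex-5-en-1-yl)lithium | C=C[C@@H](C)CCC[Li] | intermediate
6 | (S)-4,4,5,5-tetramethyl-2-(4-methylhex-5-en-1-yl)-1,3,2-dioxaborolane | C=C[C@@H](C)CCCB1OC(C)(C)C(C)(C)O1 | intermediate
7 | (E)-geranylacetone, (5E)-6,10-dimethylundeca-5,9-dien-2-one | CC(=O)CC/C=C(\C)CCC=C(C)C | starting material
8 | (2S,5E)-6,10-dimethylundeca-5,9-dien-2-ol | C[C@H](O)CC/C=C(\C)CCC=C(C)C | intermediate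
9 | (2R,5E)-6,10-dimethylundeca-5,9-dien-2-yl 2,4,6-triisopropylbenzoate | C[C@@H](OC(=O)c1c(C(C)C)cc(C(C)C)cc1C(C)C)CC/C=C(\C)CCC=C(C)C | intermediate
10 | tertiary α-lithiated benzoate of 9 (lithium in place of the carbinol hydrogen, configuration retained) | C[C@@]([Li])(OC(=O)c1c(C(C)C)cc(C(C)C)cc1C(C)C)CC/C=C(\C)CCC=C(C)C | intermediate
11 | lithium boronate complex of 10 with 6 | C[C@@]([B-]1(CCC[C@H](C)C=C)OC(C)(C)C(C)(C)O1)(OC(=O)c1c(C(C)C)cc(C(C)C)cc1C(C)C)CC/C=C(\C)CCC=C(C)C.[Li+] | intermediate
12 | 2-[(3S,7R,10E)-3,7,11,15-tetramethylhexadeca-1,10,14-trien-7-yl]-4,4,5,5-tetramethyl-1,3,2-dioxaborolane (tertiary boronic ester) | C=C[C@@H](C)CCC[C@@](C)(CC/C=C(\C)CCC=C(C)C)B1OC(C)(C)C(C)(C)O1 | intermediate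
13 | 3-((tert-butyldimethylsilyl)oxy)propan-1-ol | OCCCO[Si](C)(C)C(C)(C)C | starting material
14 | 3-((tert-butyldimethylsilyl)oxy)propyl N,N-diisopropylcarbamate | CC(C)N(C(C)C)C(=O)OCCCO[Si](C)(C)C(C)(C)C | intermediate
15 | isopropenylboronic acid pinacol ester | C=C(C)B1OC(C)(C)C(C)(C)O1 | starting material
16 | (S)-α-lithiated carbamate of 14 | [Li][C@@H](CCO[Si](C)(C)C(C)(C)C)OC(=O)N(C(C)C)C(C)C | intermediate
17 | lithium boronate complex of 16 with 15 | C=C(C)[B-]1([C@@H](CCO[Si](C)(C)C(C)(C)C)OC(=O)N(C(C)C)C(C)C)OC(C)(C)C(C)(C)O1.[Li+] | intermediate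
18 | tert-butyldimethyl{[(3R)-4-methyl-3-(4,4,5,5-tetramethyl-1,3,2-dioxaborolan-2-yl)pent-4-en-1-yl]oxy}silane | C=C(C)[C@@H](CCO[Si](C)(C)C(C)(C)C)B1OC(C)(C)C(C)(C)O1 | intermediate
19 | lithium (chloromethyl)boronate complex of 18 | C=C(C)[C@@H](CCO[Si](C)(C)C(C)(C)C)[B-]1(CCl)OC(C)(C)C(C)(C)O1.[Li+] | intermediate
20 | (R)-homologated primary boronic ester, Bpin on the new CH2 | C=C(C)[C@@H](CCO[Si](C)(C)C(C)(C)C)CB1OC(C)(C)C(C)(C)O1 | intermediate
21 | (2R)-4-((tert-butyldimethylsilyl)oxy)-2-(prop-1-en-2-yl)butan-1-ol | C=C(C)[C@@H](CCO[Si](C)(C)C(C)(C)C)CO | intermediate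
22 | (2R)-4-((tert-butyldimethylsilyl)oxy)-2-(prop-1-en-2-yl)butyl 2,4,6-triisopropylbenzoate | C=C(C)[C@@H](CCO[Si](C)(C)C(C)(C)C)COC(=O)c1c(C(C)C)cc(C(C)C)cc1C(C)C | intermediate
23 | (R)-α-lithiated benzoate of 22 | C=C(C)[C@@H](CCO[Si](C)(C)C(C)(C)C)[C@@H]([Li])OC(=O)c1c(C(C)C)cc(C(C)C)cc1C(C)C | intermediate
24 | lithium boronate complex of 23 with 12 | C=C(C)[C@@H](CCO[Si](C)(C)C(C)(C)C)[C@@H]([B-]1([C@@](C)(CCC[C@H](C)C=C)CC/C=C(\C)CCC=C(C)C)OC(C)(C)C(C)(C)O1)OC(=O)c1c(C(C)C)cc(C(C)C)cc1C(C)C.[Li+] | intermediate
25 | secondary boronic ester: CH(Bpin) (future ring C1, S) joined to the quaternary carbon (S) and to the CH(isopropenyl)CH2CH2OTBS carbon (future C6, S) | C=C[C@@H](C)CCC[C@@](C)(CC/C=C(\C)CCC=C(C)C)[C@@H](B1OC(C)(C)C(C)(C)O1)[C@H](CCO[Si](C)(C)C(C)(C)C)C(=C)C | intermediate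
26 | primary alcohol from 25 | C=C[C@@H](C)CCC[C@@](C)(CC/C=C(\C)CCC=C(C)C)[C@@H](B1OC(C)(C)C(C)(C)O1)[C@H](CCO)C(=C)C | intermediate
27 | primary iodide from 26 | C=C[C@@H](C)CCC[C@@](C)(CC/C=C(\C)CCC=C(C)C)[C@@H](B1OC(C)(C)C(C)(C)O1)[C@H](CCI)C(=C)C | intermediate
28 | 1-propynyllithium | [Li]C#CC | starting material
29 | lithium alkynylboronate complex of 27 with 28 | C=C[C@@H](C)CCC[C@@](C)(CC/C=C(\C)CCC=C(C)C)[C@@H]([B-]1(C#CC)OC(C)(C)C(C)(C)O1)[C@H](CCI)C(=C)C.[Li+] | intermediate
30 | cyclohexenyl boronic ester, the target with Bpin at ring C2 | C=C[C@@H](C)CCC[C@@](C)(CC/C=C(\C)CCC=C(C)C)[C@H]1C(B2OC(C)(C)C(C)(C)O2)=C(C)CC[C@@H]1C(=C)C | intermediate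
31 | (3S,7S,10E)-3,7,11,15-tetramethyl-7-[(1S,6S)-3-methyl-6-(prop-1-en-2-yl)cyclohex-2-en-1-yl]hexadeca-1,10,14-triene | C=C[C@@H](C)CCC[C@@](C)(CC/C=C(\C)CCC=C(C)C)[C@H]1C=C(C)CC[C@@H]1C(=C)C | target

Total step count: 15. Longest linear sequence: 9 steps (1–2–3–6–11–12–13–14–15, or 7–8–9–10–11–12–13–14–15).

Steps most likely to fail

Step 14 (proposed new method). The boronate complex may dissociate faster than it is alkylated, so that free acetylide is consumed by the iodide, or the congested array may fail to close. The fallback gives up the single operation and forms the same two bonds one after the other by known reactions, setting out from 25 and coming back at 31. Zweifel olefination of 25 (vinyllithium, THF, −78 °C; I2; NaOMe) moves C1 onto a vinyl carbon with retention and should give the vinyl silyl ether F1. CSA/MeOH then gives the alcohol F2, and Ph3P/I2/imidazole the iodide F3. CuI-catalysed coupling with isopropenylmagnesium bromide, CH2=C(CH3)MgBr, gives the metathesis precursor F4. Ring-closing metathesis with second-generation Grubbs catalyst, (H2IMes)(PCy3)Cl2Ru=CHPh, in dilute CH2Cl2 joins the C1 vinyl and C4 isopropenyl groups as C2=C3 and gives 31.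

Step 11. Formation of the boronate complex at the hindered tertiary boron may be slow, and α-lithiation next to the C6 centre may be mismatched with the diamine, costing yield or diastereoselectivity. The fallback moves the carbenoid to the other half, setting out from 12 (with 18 taken before step 9) and coming back at 25. Matteson homologation of 12 (ClCH2I, n-BuLi) with NaOH/H2O2 work-up gives the neopentyl-type alcohol F5, and N,N-diisopropylcarbamoyl chloride gives the carbamate F6. Lithiation of F6 with s-BuLi/(−)-sparteine (pro-S proton), borylation with 18 and MgBr2·OEt2-promoted 1,2-shift of the allylic carbon then form the C1–C6 bond, instead of the bond from C1 to the quaternary carbon, and give 25.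

Step 15. Protodeboronation of the hindered alkenyl boronate may be sluggish, and forcing it may move double bonds. The fallback sets out from 30 and comes back at 31: iododeboronation (NaOH, I2, THF, 0 °C) gives the alkenyl iodide F7, and lithium–iodine exchange (t-BuLi, Et2O, −78 °C) with MeOH quench gives 31.

Further compounds
F1 | step 14 | vinyl silyl ether (Bpin of 25 replaced by vinyl with retention) | C=C[C@@H](C)CCC[C@@](C)(CC/C=C(\C)CCC=C(C)C)[C@@H](C=C)[C@H](CCO[Si](C)(C)C(C)(C)C)C(=C)C
F2 | step 14 | primary alcohol from F1 | C=C[C@@H](C)CCC[C@@](C)(CC/C=C(\C)CCC=C(C)C)[C@@H](C=C)[C@H](CCO)C(=C)C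
F3 | step 14 | primary iodide from F2 | C=C[C@@H](C)CCC[C@@](C)(CC/C=C(\C)CCC=C(C)C)[C@@H](C=C)[C@H](CCI)C(=C)C
F4 | step 14 | metathesis precursor with isopropenyl on C4 | C=C[C@@H](C)CCC[C@@](C)(CC/C=C(\C)CCC=C(C)C)[C@@H](C=C)[C@H](CCC(C)=C)C(=C)C
F5 | step 11 | neopentyl-type alcohol, CH2OH on the quaternary carbon | C=C[C@@H](C)CCC[C@@](C)(CC/C=C(\C)CCC=C(C)C)CO
F6 | step 11 | N,N-diisopropylcarbamate of F5 | C=C[C@@H](C)CCC[C@@](C)(CC/C=C(\C)CCC=C(C)C)COC(=O)N(C(C)C)C(C)C
F7 | step 15 | alkenyl iodide, iodine at ring C2 | C=C[C@@H](C)CCC[C@@](C)(CC/C=C(\C)CCC=C(C)C)[C@H]1C(I)=C(C)CC[C@@H]1C(=C)C
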